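**Plan**
1. Halimane numbering: ring A = C1–C5 and C10, ring B = C5–C10, chain C11–C16 on C9. Cuts, in order: the C7 O–acyl bond; C13–O and C14=C15 (back through epoxy alcohol and enoate to a methyl ketone); the C6 and C7 oxygens (back to a C6 enone); C4–C5 (ring A); C10–C1; C9–CH3 and C9–C11.
2. Feature used: C4(CH3)2–C5=C10 next to oxygenated C6 is a β-cyclogeranyl (β-damascone-type) array, so ring A is the cyclization product of the ring B enone C6(=O)–C5H=C10–CH2CH2CH=C(CH3)2.
3. Forward: ring B is the chiral-pool enone; two α′-alkylations build quaternary C9; Grignard addition plus oxidative 1,3-transposition give the cyclization substrate; acid closes ring A last; then side chain and oxygenation.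
4. Stereochemistry: C8 from (R)-5-methylcyclohex-2-en-1-one; C9 by methylation anti to the C8 methyl; C7 by enolate hydroxylation anti to the C8 methyl; C6 by equatorial attack of a bulky hydride; C13 by Sharpless epoxidation with D-(−)-diethyl tartrate.

Key step: step 6

Remark: (R)-5-methylcyclohex-2-en-1-one (3) is taken as a purchasable chiral-pool enone (it is the short degradation product of (R)-(+)-pulegone).

Step 1
Reactants: 1 2-(2-bromoethyl)-2-methyl-1,3-dioxolane
Product: 2 2-(2-iodoethyl)-2-methyl-1,3-dioxolane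
Conditions: NaI, NaHCO3, acetone, reflux
Reagents that add atoms: sodium iodide, [Na+].[I-]
Why: Finkelstein halide exchange (SN2, driven by precipitation of NaBr) should give the primary iodide, which is reactive enough for ketone enolate alkylation.

Step 2
Reactants: 3 (R)-5-methylcyclohex-2-en-1-one; 2 2-(2-iodoethyl)-2-methyl-1,3-dioxolane
Product: 5 (5R,6S)-5-methyl-6-[2-(2-methyl-1,3-dioxolan-2-yl)ethyl]cyclohex-2-en-1-one, via lithium dienolate 4 (not isolated)
Conditions: LiN(i-Pr)2, THF, −78 °C; then 2, HMPA, −78 to −20 °C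
Reagents that add atoms: none
Why: Kinetic α′-deprotonation gives the cross-conjugated dienolate, which undergoes SN2 enolate C-alkylation mainly anti to the C8 methyl; the configuration of the new C9–H centre does not matter because it is planarized in step 3.

Step 3
Reactants: 5 (5R,6S)-5-methyl-6-[2-(2-methyl-1,3-dioxolan-2-yl)ethyl]cyclohex-2-en-1-one
Product: 7 (5R,6R)-5,6-dimethyl-6-[2-(2-methyl-1,3-dioxolan-2-yl)ethyl]cyclohex-2-en-1-one, via lithium enolate 6 (not isolated)
Conditions: LiN(i-Pr)2, THF, −78 to −40 °C; then MeI, −78 to 0 °C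
Reagents that add atoms: iodomethane, CI
Why: Second kinetic α′-enolization and enolate alkylation; in the tetrasubstituted enolate A(1,2) strain turns the C8 methyl pseudoaxial and iodomethane enters from the opposite face, so the C9 methyl should end trans to the C8 methyl and the chain cis, which sets the quaternary centre.

Step 4
Reactants: 7 (5R,6R)-5,6-dimethyl-6-[2-(2-methyl-1,3-dioxolan-2-yl)ethyl]cyclohex-2-en-1-one; 8 5-bromo-2-methylpent-2-ene
Product: 10 (5R,6R)-5,6-dimethyl-6-[2-(2-methyl-1,3-dioxolan-2-yl)ethyl]-1-(4-methylpent-3-en-1-yl)cyclohex-2-en-1-ol as a mixture of both C1 epimers, via (4-methylpent-3-en-1-yl)magnesium bromide 9 (not isolated)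
Conditions: 8, Mg, THF, rt; then LaCl3·2LiCl, 7, THF, 0 °C; H2O
Reagents that add atoms: none
Why: Grignard 1,2-addition to the hindered enone carbonyl, which has no α′-hydrogen (the Lewis acid LaCl3·2LiCl suppresses 1,4-addition and γ-deprotonation); both carbinol epimers serve because this carbon becomes sp2 in step 5.

Step 5
Reactants: 10 (5R,6R)-5,6-dimethyl-6-[2-(2-methyl-1,3-dioxolan-2-yl)ethyl]-1-(4-methylpent-3-en-1-yl)cyclohex-2-en-1-ol
Product: 11 (4R,5R)-4,5-dimethyl-4-[2-(2-methyl-1,3-dioxolan-2-yl)ethyl]-3-(4-methylpent-3-en-1-yl)cyclohex-2-en-1-one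
Conditions: C5H5NH[CrO3Cl], NaOAc, 4 Å molecular sieves, CH2Cl2, rt
Reagents that add atoms: pyridinium chlorochromate, [O-][Cr](=O)(=O)Cl.c1cc[nH+]cc1
Why: Oxidative 1,3-transposition of a tertiary allylic alcohol (Babler–Dauben oxidation): the chromate ester shifts by a [3,3] process to C6 and is oxidized to the C6 ketone with the alkene at C5=C10, and the buffered medium should spare the dioxolane and the trisubstituted alkene.

Step 6
Reactants: 11 (4R,5R)-4,5-dimethyl-4-[2-(2-methyl-1,3-dioxolan-2-yl)ethyl]-3-(4-methylpent-3-en-1-yl)cyclohex-2-en-1-one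
Product: 13 (3R,4R)-3,4,8,8-tetramethyl-4-(3-oxobutyl)-3,4,5,6,7,8-hexahydronaphthalen-1(2H)-one, via bicyclic enone ketal 12 (not isolated)
Conditions: MeSO3H (5 equiv), CH2Cl2, 0 °C to rt; then H2O, THF, rt
Reagents that add atoms: water, O
Why: Markovnikov protonation of the trisubstituted chain alkene gives the tertiary C4 cation, which is captured by C5, the α-carbon of the β,β-disubstituted enone (directly or through its extended dienol); loss of H5, now α to the C6 carbonyl, restores the conjugated tetrasubstituted C5=C10 enone, and aqueous acid then hydrolyses the dioxolane. The closest known reaction type is the acid-mediated cation–olefin cyclization of geranic esters to cyclogeranates and of pseudo-damascones and pseudoionone to β-damascone and β-ionone, in which the same carbonyl–CH=C(R)–CH2CH2–CH=C(CH3)2 array closes the same gem-dimethylcyclohexene. Ring A closes in a 6-endo-trig mode with respect to the C5=C10 π bond (both alkene carbons end up in the new ring) through a chair-like array tethered at C10. No stereocentre is created, and C9 (quaternary) and C8 (not α to a carbonyl) cannot epimerize. The step needs protonation of the electron-rich alkene in preference to the enone, closure at C5 in preference to a 1,2-shift from C9 to C10, and the conjugated 5(10)-ene in preference to the 1(10)-ene: the three-carbon tether allows only the six-membered closure at C5, removal of the acidified H5 should outrun Wagner–Meerwein migration, and the strong acid should equilibrate any β,γ-isomer into conjugation.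

Step 7
Reactants: 13 (3R,4R)-3,4,8,8-tetramethyl-4-(3-oxobutyl)-3,4,5,6,7,8-hexahydronaphthalen-1(2H)-one
Product: 14 ethyl (2E)-3-methyl-5-[(1R,2R)-1,2,5,5-tetramethyl-4-oxo-1,2,3,4,5,6,7,8-octahydronaphthalen-1-yl]pent-2-enoate
Conditions: (EtO)2P(O)CH2CO2Et, NaH, THF, 0 °C (anion pre-formed); then 13, rt to 50 °C; E isomer separated by chromatography
Reagents that add atoms: triethyl phosphonoacetate, CCOC(=O)CP(=O)(OCC)OCC
Why: Horner–Wadsworth–Emmons olefination of the unhindered methyl ketone (the tetrasubstituted, peri-shielded C6 enone carbonyl should not react) should give mainly the E trisubstituted enoate.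

Step 8
Reactants: 14 ethyl (2E)-3-methyl-5-[(1R,2R)-1,2,5,5-tetramethyl-4-oxo-1,2,3,4,5,6,7,8-octahydronaphthalen-1-yl]pent-2-enoate
Product: 16 ethyl (2E)-5-[(1R,2S,3R)-3-hydroxy-1,2,5,5-tetramethyl-4-oxo-1,2,3,4,5,6,7,8-octahydronaphthalen-1-yl]-3-methylpent-2-enoate, via potassium dienolate 15 (not isolated)
Conditions: KN(SiMe3)2, THF, −78 °C; then 2-(phenylsulfonyl)-3-phenyloxaziridine, −78 °C; AcOH
Reagents that add atoms: 2-(phenylsulfonyl)-3-phenyloxaziridine, O=S(=O)(c1ccccc1)N1OC1c1ccccc1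
Why: Kinetic α′-enolization at C7 followed by electrophilic enolate hydroxylation with the N-sulfonyloxaziridine; oxygen should enter anti to the adjacent C8 methyl to give the equatorial 7β-alcohol, which is also the thermodynamically preferred epimer.

Step 9
Reactants: 16 ethyl (2E)-5-[(1R,2S,3R)-3-hydroxy-1,2,5,5-tetramethyl-4-oxo-1,2,3,4,5,6,7,8-octahydronaphthalen-1-yl]-3-methylpent-2-enoate
Product: 18 (2E)-5-[(1R,2S,3R,4S)-3,4-dihydroxy-1,2,5,5-tetramethyl-1,2,3,4,5,6,7,8-octahydronaphthalen-1-yl]-3-methylpent-2-en-1-ol, via diol ester 17 (not isolated)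
Conditions: LiBH(s-Bu)3, THF, −78 to −40 °C; then i-Bu2AlH, −78 to 0 °C; aq. potassium sodium tartrate
Reagents that add atoms: none
Why: The bulky borohydride should reduce the β,β-disubstituted enone in 1,2-fashion along the equatorial trajectory, giving the pseudoaxial 6β-alcohol cis to the equatorial 7β-oxygen (diastereoselective ketone reduction), and i-Bu2AlH then reduces the enoate to the E allylic alcohol.

Step 10
Reactants: 18 (2E)-5-[(1R,2S,3R,4S)-3,4-dihydroxy-1,2,5,5-tetramethyl-1,2,3,4,5,6,7,8-octahydronaphthalen-1-yl]-3-methylpent-2-en-1-ol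
Product: 19 (1S,2R,3S,4R)-4-{2-[(2R,3R)-3-(hydroxymethyl)-2-methyloxiran-2-yl]ethyl}-3,4,8,8-tetramethyl-1,2,3,4,5,6,7,8-octahydronaphthalene-1,2-diol
Conditions: Ti(Oi-Pr)4 (1.2 equiv), D-(−)-diethyl tartrate (1.4 equiv), t-BuOOH, 4 Å molecular sieves, CH2Cl2, −25 °C
Reagents that add atoms: tert-butyl hydroperoxide, CC(C)(C)OO
Why: Sharpless asymmetric epoxidation of the primary E-trisubstituted allylic alcohol; reagent control by the D-(−)-tartrate should give the (2R,3R)-epoxy alcohol, which fixes C13 as R, while the hindered secondary ring allylic alcohol with its tetrasubstituted alkene should react far more slowly.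

Step 11
Reactants: 19 (1S,2R,3S,4R)-4-{2-[(2R,3R)-3-(hydroxymethyl)-2-methyloxiran-2-yl]ethyl}-3,4,8,8-tetramethyl-1,2,3,4,5,6,7,8-octahydronaphthalene-1,2-diol
Product: 21 (1S,2R,3S,4R)-4-[(3R)-3-hydroxy-3-methylpent-4-en-1-yl]-3,4,8,8-tetramethyl-1,2,3,4,5,6,7,8-octahydronaphthalene-1,2-diol, via epoxy iodide 20 (not isolated)
Conditions: PPh3, I2, imidazole, THF, 0 °C; then Zn dust, AcOH, EtOH, 0 °C to rt
Reagents that add atoms: none
Why: Appel-type iodination of the primary alcohol followed by zinc-mediated reductive β-elimination, which opens the epoxide to the vinyl carbinol; the C13–O bond is never broken, so C13 keeps its R configuration.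

Step 12
Reactants: 21 (1S,2R,3S,4R)-4-[(3R)-3-hydroxy-3-methylpent-4-en-1-yl]-3,4,8,8-tetramethyl-1,2,3,4,5,6,7,8-octahydronaphthalene-1,2-diol
Product: 22 (1S,2R,3S,4R)-1-hydroxy-4-[(3R)-3-hydroxy-3-methylpent-4-en-1-yl]-3,4,8,8-tetramethyl-1,2,3,4,5,6,7,8-octahydronaphthalen-2-yl acetate
Conditions: Ac2O (1.1 equiv), pyridine, CH2Cl2, −20 to 0 °C
Reagents that add atoms: acetic anhydride, CC(=O)OC(C)=O
Why: Site-selective acylation of the equatorial, less hindered C7 hydroxyl; the pseudoaxial allylic C6 hydroxyl sits next to the C4 gem-dimethyl group and the C13 hydroxyl is tertiary, so both should react much more slowly.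

**Compound list**
1 | 2-(2-bromoethyl)-2-methyl-1,3-dioxolane | CC1(CCBr)OCCO1 | starting material
2 | 2-(2-iodoethyl)-2-methyl-1,3-dioxolane | CC1(CCI)OCCO1 | intermediate
3 | (R)-5-methylcyclohex-2-en-1-one | C[C@@H]1CC=CC(=O)C1 | starting material
4 | lithium (3R)-3-methylcyclohexa-1,5-dien-1-olate (kinetic α′-enolate of 3) | C[C@@H]1CC=CC(O[Li])=C1 | intermediate
5 | (5R,6S)-5-methyl-6-[2-(2-methyl-1,3-dioxolan-2-yl)ethyl]cyclohex-2-en-1-one (chain trans to the 5-methyl) | CC1(CC[C@@H]2C(=O)C=CC[C@H]2C)OCCO1 | intermediate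
6 | lithium (3R)-3-methyl-2-[2-(2-methyl-1,3-dioxolan-2-yl)ethyl]cyclohexa-1,5-dien-1-olate | CC1(CCC2=C(O[Li])C=CC[C@H]2C)OCCO1 | intermediate
7 | (5R,6R)-5,6-dimethyl-6-[2-(2-methyl-1,3-dioxolan-2-yl)ethyl]cyclohex-2-en-1-one | CC1(CC[C@@]2(C)C(=O)C=CC[C@H]2C)OCCO1 | intermediate
8 | 5-bromo-2-methylpent-2-ene | CC(C)=CCCBr | starting material
9 | (4-methylpent-3-en-1-yl)magnesium bromide | CC(C)=CCC[Mg]Br | intermediate
10 | (5R,6R)-5,6-dimethyl-6-[2-(2-methyl-1,3-dioxolan-2-yl)ethyl]-1-(4-methylpent-3-en-1-yl)cyclohex-2-en-1-ol (both C1 epimers) | CC1(CC[C@@]2(C)C(O)(CCC=C(C)C)C=CC[C@H]2C)OCCO1 | intermediate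
11 | (4R,5R)-4,5-dimethyl-4-[2-(2-methyl-1,3-dioxolan-2-yl)ethyl]-3-(4-methylpent-3-en-1-yl)cyclohex-2-en-1-one | CC1(CC[C@@]2(C)C(CCC=C(C)C)=CC(=O)C[C@H]2C)OCCO1 | intermediate
12 | (3R,4R)-3,4,8,8-tetramethyl-4-[2-(2-methyl-1,3-dioxolan-2-yl)ethyl]-3,4,5,6,7,8-hexahydronaphthalen-1(2H)-one | CC1(CC[C@@]2(C)C3=C(C(=O)C[C@H]2C)C(C)(C)CCC3)OCCO1 | intermediate
13 | (3R,4R)-3,4,8,8-tetramethyl-4-(3-oxobutyl)-3,4,5,6,7,8-hexahydronaphthalen-1(2H)-one | CC(=O)CC[C@@]1(C)C2=C(C(=O)C[C@H]1C)C(C)(C)CCC2 | intermediate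
14 | ethyl (2E)-3-methyl-5-[(1R,2R)-1,2,5,5-tetramethyl-4-oxo-1,2,3,4,5,6,7,8-octahydronaphthalen-1-yl]pent-2-enoate | CCOC(=O)/C=C(\C)CC[C@@]1(C)C2=C(C(=O)C[C@H]1C)C(C)(C)CCC2 | intermediate
15 | potassium (3R,4R)-4-[(3E)-5-ethoxy-3-methyl-5-oxopent-3-en-1-yl]-3,4,8,8-tetramethyl-3,4,5,6,7,8-hexahydronaphthalen-1-olate (C6=C7 enolate of 14) | CCOC(=O)/C=C(\C)CC[C@@]1(C)C2=C(C(O[K])=C[C@H]1C)C(C)(C)CCC2 | intermediate
16 | ethyl (2E)-5-[(1R,2S,3R)-3-hydroxy-1,2,5,5-tetramethyl-4-oxo-1,2,3,4,5,6,7,8-octahydronaphthalen-1-yl]-3-methylpent-2-enoate | CCOC(=O)/C=C(\C)CC[C@@]1(C)C2=C(C(=O)[C@H](O)[C@H]1C)C(C)(C)CCC2 | intermediate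
17 | ethyl (2E)-5-[(1R,2S,3R,4S)-3,4-dihydroxy-1,2,5,5-tetramethyl-1,2,3,4,5,6,7,8-octahydronaphthalen-1-yl]-3-methylpent-2-enoate | CCOC(=O)/C=C(\C)CC[C@@]1(C)C2=C([C@H](O)[C@H](O)[C@H]1C)C(C)(C)CCC2 | intermediate
18 | (2E)-5-[(1R,2S,3R,4S)-3,4-dihydroxy-1,2,5,5-tetramethyl-1,2,3,4,5,6,7,8-octahydronaphthalen-1-yl]-3-methylpent-2-en-1-ol | OC/C=C(\C)CC[C@@]1(C)C2=C([C@H](O)[C@H](O)[C@H]1C)C(C)(C)CCC2 | intermediate
19 | (1S,2R,3S,4R)-4-{2-[(2R,3R)-3-(hydroxymethyl)-2-methyloxiran-2-yl]ethyl}-3,4,8,8-tetramethyl-1,2,3,4,5,6,7,8-octahydronaphthalene-1,2-diol | OC[C@H]1O[C@]1(C)CC[C@@]2(C)C3=C([C@H](O)[C@H](O)[C@H]2C)C(C)(C)CCC3 | intermediate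
20 | epoxy iodide: 19 with the primary hydroxyl replaced by iodine, same spatial arrangement | IC[C@H]1O[C@]1(C)CC[C@@]2(C)C3=C([C@H](O)[C@H](O)[C@H]2C)C(C)(C)CCC3 | intermediate
21 | (1S,2R,3S,4R)-4-[(3R)-3-hydroxy-3-methylpent-4-en-1-yl]-3,4,8,8-tetramethyl-1,2,3,4,5,6,7,8-octahydronaphthalene-1,2-diol | C=C[C@](C)(O)CC[C@@]1(C)C2=C([C@H](O)[C@H](O)[C@H]1C)C(C)(C)CCC2 | intermediate
22 | (1S,2R,3S,4R)-1-hydroxy-4-[(3R)-3-hydroxy-3-methylpent-4-en-1-yl]-3,4,8,8-tetramethyl-1,2,3,4,5,6,7,8-octahydronaphthalen-2-yl acetate | C=C[C@](C)(O)CC[C@@]1(C)C2=C([C@H](O)[C@H](OC(C)=O)[C@H]1C)C(C)(C)CCC2 | target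

**Totals**
Total step count: 12. Longest linear sequence: 12 steps (1 to 22); 11 steps from enone 3.

**Steps most likely to fail**

Step 6. The unmasked C13 carbonyl (or the oxocarbenium ion from the dioxolane) may intercept the dienol or the cations in an acid aldol-type side reaction, and the closure may stall at the non-conjugated alkene isomer. The fallback changes the order of events so that the cationic closure is run on a substrate whose side chain is already the acid-inert enoate. It sets out from 11: ketal hydrolysis (pyridinium p-toluenesulfonate, acetone/H2O, 50 °C) should give (4R,5R)-4,5-dimethyl-3-(4-methylpent-3-en-1-yl)-4-(3-oxobutyl)cyclohex-2-en-1-one F1. Horner–Wadsworth–Emmons olefination of F1 (pre-formed sodium salt of triethyl phosphonoacetate, THF) should give ethyl (2E)-5-[(1R,6R)-1,6-dimethyl-2-(4-methylpent-3-en-1-yl)-4-oxocyclohex-2-en-1-yl]-3-methylpent-2-enoate F2. MeSO3H in CH2Cl2 then closes ring A on F2, and the route is rejoined at 14.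

Step 9. Hydride delivery to C6 may show poor facial selectivity (axial attack gives the trans-diol), or conjugate reduction may compete. The fallback makes the cis-diol by syn-dihydroxylation instead and sets out from 14. Kinetic enolization and O-triflation (KN(SiMe3)2, PhNTf2, THF, −78 °C) should give the ring B dienyl triflate F3 (triflate on C6, alkenes C6=C7 and C5=C10). Reduction with Pd(OAc)2, PPh3, Bu3N and HCO2H in DMF should give the ring B 5(10),6-diene F4. OsO4 (catalytic) with N-methylmorpholine N-oxide should dihydroxylate the disubstituted C6=C7 bond from the face anti to the C8 methyl. This gives 17, where the route is rejoined; 17 is then reduced with i-Bu2AlH as in the second stage of step 9.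

Step 12. Acylation may lack site selectivity (reaction at O6, diacetylation) or the acetyl group may migrate. The fallback replaces direct acylation by activation of the cis-diol as a tin acetal and sets out from 21. Bu2SnO in MeOH at reflux should give the 6,7-O-dibutylstannylene acetal F5. Acetyl chloride in CH2Cl2 at 0 °C should then acylate the equatorial C7 oxygen and give 22.

**Further compounds**
F1 | step 6 | (4R,5R)-4,5-dimethyl-3-(4-methylpent-3-en-1-yl)-4-(3-oxobutyl)cyclohex-2-en-1-one | CC(=O)CC[C@@]1(C)C(CCC=C(C)C)=CC(=O)C[C@H]1C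
F2 | step 6 | ethyl (2E)-5-[(1R,6R)-1,6-dimethyl-2-(4-methylpent-3-en-1-yl)-4-oxocyclohex-2-en-1-yl]-3-methylpent-2-enoate | CCOC(=O)/C=C(\C)CC[C@@]1(C)C(CCC=C(C)C)=CC(=O)C[C@H]1C
F3 | step 9 | ring B dienyl triflate of 14 (C6–OTf, C6=C7, C5=C10) | CCOC(=O)/C=C(\C)CC[C@@]1(C)C2=C(C(OS(=O)(=O)C(F)(F)F)=C[C@H]1C)C(C)(C)CCC2
F4 | step 9 | ring B 5(10),6-diene enoate | CCOC(=O)/C=C(\C)CC[C@@]1(C)C2=C(C=C[C@H]1C)C(C)(C)CCC2
F5 | step 12 | 6,7-O-dibutylstannylene acetal of 21 | C=C[C@](C)(O)CC[C@@]1(C)C2=C([C@@H]3O[Sn](CCCC)(CCCC)O[C@@H]3[C@H]1C)C(C)(C)CCC2
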